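## Retrosynthetic overview

- The target is unmasked last from its O5-benzyl, O4'-acetyl form: a lipase removes the aryl acetate without touching the aryl lactone, then hydrogenolysis removes the benzyl group. Until then the benzyl ether blocks the only other oxygen that could lactonise, so the 8-acyl pattern cannot scramble to 6-acyl.
- The lactone carbonyl comes from oxidation of a chroman-2-ol.
- The chroman-2-ol comes from one asymmetric iminium-catalysed Friedel–Crafts/hemiacetalisation between a symmetrical 4-O-benzyl acylphloroglucinol and (E)-4-acetoxycinnamaldehyde. This forms the C4–C4a bond, sets the only stereocentre (C4, S) and closes the ring.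
- The acylphloroglucinol comes from phloroglucinol and 3-phenylpropanenitrile (Hoesch), then para-selective O-benzylation; the enal comes from 4-hydroxycinnamaldehyde.
- Ring order: both benzene rings are bought; the oxygen heterocycle is the only ring made (lactol in step 4, lactone in step 5).

Assumption: the face selectivity in step 4 follows the usual shielding model of diarylprolinol silyl ethers, so the (S)-catalyst gives 4S; this is a prediction, to be confirmed by chiral HPLC and optical rotation on 10, with the (R)-catalyst used if the sense is reversed.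

## Route

Step 1
Reactants: 1 benzene-1,3,5-triol (phloroglucinol); 2 3-phenylpropanenitrile
Product: 4 3-phenyl-1-(2,4,6-trihydroxyphenyl)propan-1-one, via ketiminium chloride 3 (not isolated)
Conditions: ZnCl2 (0.2 equiv), HCl gas, Et2O, 0 °C; then H2O, reflux
Reagents that add atoms: water O
Why: Houben–Hoesch acylation, in which the HCl/ZnCl2-activated nitrile attacks the very electron-rich phloroglucinol once, the precipitated ketiminium salt is too deactivated for a second acylation, and boiling water hydrolyses it to the ketone.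

Step 2
Reactants: 4 3-phenyl-1-(2,4,6-trihydroxyphenyl)propan-1-one
Product: 5 1-[4-(benzyloxy)-2,6-dihydroxyphenyl]-3-phenylpropan-1-one
Conditions: BnOH (1.0 equiv), PPh3 (1.1 equiv), diisopropyl azodicarboxylate (DIAD, 1.1 equiv), THF, 0 °C → rt
Reagents that add atoms: benzyl alcohol OCc1ccccc1
Why: Mitsunobu etherification, which is O-selective and goes to the most acidic, unchelated hydroxyl para to the ketone, so the two ortho hydroxyls stay free and the ring keeps two equivalent nucleophilic CH positions.

Step 3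
Reactants: 6 (2E)-3-(4-hydroxyphenyl)prop-2-enal
Product: 7 4-[(1E)-3-oxoprop-1-en-1-yl]phenyl acetate
Conditions: Ac2O, pyridine, CH2Cl2, 0 °C → rt
Reagents that add atoms: acetic anhydride CC(=O)OC(C)=O
Why: Plain O-acetylation of a phenol, which turns the strongly donating hydroxyl into a weakly withdrawing acetoxy group so that the enal becomes a good iminium acceptor and the phenol is masked against oxidation.

Step 4
Reactants: 5 1-[4-(benzyloxy)-2,6-dihydroxyphenyl]-3-phenylpropan-1-one (1.5 equiv); 7 4-[(1E)-3-oxoprop-1-en-1-yl]phenyl acetate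
Product: 9 4-[(4S)-5-(benzyloxy)-2,7-dihydroxy-8-(3-phenylpropanoyl)-3,4-dihydro-2H-chromen-4-yl]phenyl acetate, via open-chain aldehyde 8 (not isolated)
Conditions: (S)-α,α-diphenylprolinol trimethylsilyl ether (20 mol%), PhCO2H (20 mol%), CH2Cl2, 0 °C → rt
Reagents that add atoms: none
Why: Iminium-activated Friedel–Crafts-type Michael addition followed by hemiacetalisation, in which the acylphloroglucinol reacts as a vinylogous acid (like cyclic 1,3-diketones, 4-hydroxycoumarin and naphthols in the same catalysis) at one of its two equivalent ring CH positions on the enal face not shielded by the CPh2(OSiMe3) group of the catalyst, which sets C4 as S, and the only hydroxyl ortho to the new bond, the one next to the ketone, closes the ring so that the acyl group must end up at C8.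

Step 5
Reactants: 9 4-[(4S)-5-(benzyloxy)-2,7-dihydroxy-8-(3-phenylpropanoyl)-3,4-dihydro-2H-chromen-4-yl]phenyl acetate
Product: 10 4-[(4S)-5-(benzyloxy)-7-hydroxy-2-oxo-8-(3-phenylpropanoyl)-3,4-dihydro-2H-chromen-4-yl]phenyl acetate
Conditions: pyridinium chlorochromate [C5H5NH][CrO3Cl] (1.5 equiv), 4 Å molecular sieves, CH2Cl2, rt
Reagents that add atoms: none
Why: Oxidation of a lactol (cyclic hemiacetal) to the lactone by hexavalent chromium, a standard way to turn chroman-2-ols into chroman-2-ones, in which the remaining phenol is deactivated by its hydrogen bond to the ortho ketone and C4 is not touched.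

Step 6
Reactants: 10 4-[(4S)-5-(benzyloxy)-7-hydroxy-2-oxo-8-(3-phenylpropanoyl)-3,4-dihydro-2H-chromen-4-yl]phenyl acetate
Product: 11 (4S)-5-(benzyloxy)-7-hydroxy-4-(4-hydroxyphenyl)-8-(3-phenylpropanoyl)-3,4-dihydro-2H-chromen-2-one
Conditions: Candida antarctica lipase B (immobilised, Novozym 435), n-BuOH (5 equiv), MTBE, 40 °C
Reagents that add atoms: none
Why: Lipase-catalysed alcoholysis (transesterification) of the aryl acetate, in which the serine hydrolase accepts the small acetyl group on the exposed para-acetoxyphenyl ring but not the bulky diaryl-substituted lactone acyl group, so the phenol is freed under neutral conditions without opening the dihydrocoumarin while the O5 benzyl ether still blocks the alternative lactone position.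

Step 7
Reactants: 11 (4S)-5-(benzyloxy)-7-hydroxy-4-(4-hydroxyphenyl)-8-(3-phenylpropanoyl)-3,4-dihydro-2H-chromen-2-one
Product: 12 (4S)-5,7-dihydroxy-4-(4-hydroxyphenyl)-8-(3-phenylpropanoyl)-3,4-dihydro-2H-chromen-2-one
Conditions: H2 (1 atm), 10% Pd on carbon, EtOAc, rt
Reagents that add atoms: none
Why: Catalytic hydrogenolysis of the benzyl aryl ether under neutral conditions, which leaves the chelated aryl ketone, the lactone and the C4 stereocentre untouched and avoids acid- or base-induced translactonisation to the 6-acyl isomer.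

## Compound list

1 | benzene-1,3,5-triol (phloroglucinol) | Oc1cc(O)cc(O)c1 | starting material
2 | 3-phenylpropanenitrile | N#CCCc1ccccc1 | starting material
3 | 3-phenyl-1-(2,4,6-trihydroxyphenyl)propan-1-iminium chloride (ketiminium chloride) | [Cl-].[NH2+]=C(CCc1ccccc1)c1c(O)cc(O)cc1O | intermediate
4 | 3-phenyl-1-(2,4,6-trihydroxyphenyl)propan-1-one | O=C(CCc1ccccc1)c1c(O)cc(O)cc1O | intermediate
5 | 1-[4-(benzyloxy)-2,6-dihydroxyphenyl]-3-phenylpropan-1-one | O=C(CCc1ccccc1)c1c(O)cc(OCc2ccccc2)cc1O | intermediate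
6 | (2E)-3-(4-hydroxyphenyl)prop-2-enal | O=C/C=C/c1ccc(O)cc1 | starting material
7 | 4-[(1E)-3-oxoprop-1-en-1-yl]phenyl acetate | CC(=O)Oc1ccc(/C=C/C=O)cc1 | intermediate
8 | 4-[(1S)-1-[6-(benzyloxy)-2,4-dihydroxy-3-(3-phenylpropanoyl)phenyl]-3-oxopropyl]phenyl acetate (open-chain aldehyde) | O=CC[C@@H](c1ccc(OC(C)=O)cc1)c1c(OCc2ccccc2)cc(O)c(C(=O)CCc2ccccc2)c1O | intermediate
9 | 4-[(4S)-5-(benzyloxy)-2,7-dihydroxy-8-(3-phenylpropanoyl)-3,4-dihydro-2H-chromen-4-yl]phenyl acetate (both C2 epimers) | OC1C[C@@H](c2ccc(OC(C)=O)cc2)c2c(OCc3ccccc3)cc(O)c(C(=O)CCc3ccccc3)c2O1 | intermediate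
10 | 4-[(4S)-5-(benzyloxy)-7-hydroxy-2-oxo-8-(3-phenylpropanoyl)-3,4-dihydro-2H-chromen-4-yl]phenyl acetate | O=C1C[C@@H](c2ccc(OC(C)=O)cc2)c2c(OCc3ccccc3)cc(O)c(C(=O)CCc3ccccc3)c2O1 | intermediate
11 | (4S)-5-(benzyloxy)-7-hydroxy-4-(4-hydroxyphenyl)-8-(3-phenylpropanoyl)-3,4-dihydro-2H-chromen-2-one | O=C1C[C@@H](c2ccc(O)cc2)c2c(OCc3ccccc3)cc(O)c(C(=O)CCc3ccccc3)c2O1 | intermediate
12 | (4S)-5,7-dihydroxy-4-(4-hydroxyphenyl)-8-(3-phenylpropanoyl)-3,4-dihydro-2H-chromen-2-one | O=C1C[C@@H](c2ccc(O)cc2)c2c(O)cc(O)c(C(=O)CCc3ccccc3)c2O1 | target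

## Step count and risks

Total steps: 7. Longest linear sequence: 6 (steps 1, 2, 4, 5, 6, 7; step 3 is a one-step side branch).

**Most likely to fail: step 4.** The acyl group lowers the nucleophilicity of 5, and conversion or ee may be poor. The fallback sets out from 5 and comes back at 10, building the stereocentre by aryl transfer to a coumarin instead. Vilsmeier–Haack formylation of 5 (POCl3, DMF, EtOAc, 0 °C → rt, then water) at either of the two equivalent ring positions gives 6-(benzyloxy)-2,4-dihydroxy-3-(3-phenylpropanoyl)benzaldehyde F1. Wittig olefination with ethyl (triphenylphosphoranylidene)acetate in refluxing N,N-diethylaniline gives ethyl (2E)-3-[6-(benzyloxy)-2,4-dihydroxy-3-(3-phenylpropanoyl)phenyl]prop-2-enoate F2. In the same pot F2 isomerises and lactonises onto its only ortho hydroxyl to 5-(benzyloxy)-7-hydroxy-8-(3-phenylpropanoyl)-2H-chromen-2-one F3. Hayashi–Miyaura asymmetric 1,4-addition of (4-acetoxyphenyl)boronic acid to F3 then gives 10. Conditions for this last reaction are Rh(acac)(C2H4)2 with (S)-5,5'-bis(diphenylphosphino)-4,4'-bi-1,3-benzodioxole ((S)-SEGPHOS) in dioxane/H2O 10:1 at 60 °C without added base. The ligand enantiomer is chosen by analogy with simple coumarins and checked as in step 4. Steps 6 and 7 follow unchanged.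

**Second: step 2.** Mono-benzylation may give mixtures with the 2,4-dibenzyl ether. The fallback sets out from 4 and comes back at 5, differentiating the hydroxyls enzymatically. Peracetylation of 4 (Ac2O, pyridine) gives 2-(3-phenylpropanoyl)benzene-1,3,5-triyl triacetate F4. Lipase-catalysed alcoholysis (porcine pancreatic lipase or Candida antarctica lipase B, n-BuOH, THF, 40 °C) removes only the acetate para to the ketone and spares the two hindered ortho acetates, giving 5-hydroxy-2-(3-phenylpropanoyl)-1,3-phenylene diacetate F5. Mitsunobu benzylation of the single free phenol (BnOH, PPh3, DIAD, THF) gives 5-(benzyloxy)-2-(3-phenylpropanoyl)-1,3-phenylene diacetate F6. Methanolysis (K2CO3, MeOH, 0 °C) removes both acetates and returns 5.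

**Third: step 5.** The chromium oxidant may attack the free phenol or the electron-rich ring. The fallback sets out from 9 and comes back at 10, oxidising the ring-opened hydroxy aldehyde tautomer instead. Pinnick oxidation (NaClO2, NaH2PO4, excess 2-methyl-2-butene, t-BuOH/H2O, 0 °C) gives (3S)-3-[4-(acetyloxy)phenyl]-3-[6-(benzyloxy)-2,4-dihydroxy-3-(3-phenylpropanoyl)phenyl]propanoic acid F7. Acid-catalysed lactonisation (catalytic p-toluenesulfonic acid, toluene, 60 °C) onto the only hydroxyl ortho to the side chain returns 10.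

## Further compounds

F1 | step 4 | 6-(benzyloxy)-2,4-dihydroxy-3-(3-phenylpropanoyl)benzaldehyde | O=Cc1c(OCc2ccccc2)cc(O)c(C(=O)CCc2ccccc2)c1O
F2 | step 4 | ethyl (2E)-3-[6-(benzyloxy)-2,4-dihydroxy-3-(3-phenylpropanoyl)phenyl]prop-2-enoate | CCOC(=O)/C=C/c1c(OCc2ccccc2)cc(O)c(C(=O)CCc2ccccc2)c1O
F3 | step 4 | 5-(benzyloxy)-7-hydroxy-8-(3-phenylpropanoyl)-2H-chromen-2-one | O=C1C=Cc2c(OCc3ccccc3)cc(O)c(C(=O)CCc3ccccc3)c2O1
F4 | step 2 | 2-(3-phenylpropanoyl)benzene-1,3,5-triyl triacetate | CC(=O)Oc1cc(OC(C)=O)c(C(=O)CCc2ccccc2)c(OC(C)=O)c1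
F5 | step 2 | 5-hydroxy-2-(3-phenylpropanoyl)-1,3-phenylene diacetate | CC(=O)Oc1cc(O)cc(OC(C)=O)c1C(=O)CCc1ccccc1
F6 | step 2 | 5-(benzyloxy)-2-(3-phenylpropanoyl)-1,3-phenylene diacetate | CC(=O)Oc1cc(OCc2ccccc2)cc(OC(C)=O)c1C(=O)CCc1ccccc1
F7 | step 5 | (3S)-3-[4-(acetyloxy)phenyl]-3-[6-(benzyloxy)-2,4-dihydroxy-3-(3-phenylpropanoyl)phenyl]propanoic acid | OC(=O)C[C@@H](c1ccc(OC(C)=O)cc1)c1c(OCc2ccccc2)cc(O)c(C(=O)CCc2ccccc2)c1O
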